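**Plan**

- Retrosynthetic cuts: the C5 side chain at its alkene (Wittig reaction and ester reduction, back to a C5 aldehyde); then O1–C2 of the dihydrofuran ring; then, together, C2–C1′ (to the syringyl ring) and C3–C3a (to ring A), with the C2 oxygen traced back to boron.
- Enabling feature: C2 (holding O1 and syringyl C1′) and C3 (holding ring A carbon C3a and the CH2OH carbon) are the two neighbouring carbons of an (E)-3-oxypropenyl unit, so the core is an alkenyl boronate flanked by two aryl groups.
- Forward: a syringyllithium, an alkenyl mac boronate and a ring A bromide are joined in one conjunctive coupling to an open chain; boron is oxidised to hydroxyl; acid removes every protecting group and closes the dihydrofuran ring, the only ring made; the aldehyde is then extended by two carbons and reduced.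
- Stereochemistry: the chiral bisphosphine on palladium fixes C3; C2 is first set anti to it by the stereospecific 1,2-shift and is finally settled trans to C3 by the reversible cationic ring closure; the E side-chain alkene comes from a stabilised ylide.

Key step: step 7

Assumption: (αS,α′S,Rp,Rp)-MandyPhos, here the 1,1′-bis[(dimethylamino)(phenyl)methyl]-2,2′-bis[bis(3,5-dimethylphenyl)phosphino]ferrocene ligand, is taken to deliver the (2R) configuration at the ring A carbon by analogy with β-substituted alkenyl mac boronates; should the sense be opposite, the (αR,α′R,Sp,Sp)-ligand would be used with nothing else changed.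

**Route**

Step 1
Reactants: 1 5-bromovanillin
Product: 2 2-bromo-4-(1,3-dioxolan-2-yl)-6-methoxyphenol
Conditions: HOCH2CH2OH (5 equiv), TsOH·H2O (cat.), toluene, reflux, Dean–Stark; Et3N quench
Reagents that add atoms: ethylene glycol, OCCO
Why: Acid-catalysed acetalisation with azeotropic removal of water masks the aldehyde against the organolithium of step 7 and against Dakin oxidation in step 8, and the free phenol does not interfere.

Step 2
Reactants: 2 2-bromo-4-(1,3-dioxolan-2-yl)-6-methoxyphenol
Product: 3 2-[3-bromo-5-methoxy-4-(methoxymethoxy)phenyl]-1,3-dioxolane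
Conditions: NaH, MOMCl, DMF, 0 °C → rt
Reagents that add atoms: chloromethyl methyl ether, COCCl
Why: Williamson-type O-alkylation of the sodium phenoxide is run under basic conditions, so the acid-labile dioxolane should survive.

Step 3
Reactants: 4 4-bromo-2,6-dimethoxyphenol
Product: 5 5-bromo-1,3-dimethoxy-2-(methoxymethoxy)benzene
Conditions: NaH, MOMCl, DMF, 0 °C → rt
Reagents that add atoms: chloromethyl methyl ether, COCCl
Why: The same phenoxide O-alkylation installs an acetal that tolerates t-BuLi (both positions ortho to it are blocked by methoxy groups) and falls in the acid step that closes the ring.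

Step 4
Reactants: 6 acenaphthoquinone
Product: 7 cis-1,2-dimethyl-1,2-dihydroacenaphthylene-1,2-diol (mac diol, meso)
Conditions: AlMe3 (4 equiv), toluene, 0 °C → rt; aqueous work-up, crystallisation
Reagents that add atoms: trimethylaluminium, C[Al](C)C
Why: Double 1,2-addition of methyl to the 1,2-dione should give mainly the cis diol, because the second methyl enters anti to the bulky aluminium alkoxide, and the meso isomer is purified by crystallisation.

Step 5
Reactants: 8 (E)-3-(tert-butyldimethylsilyloxy)prop-1-enylboronic acid pinacol ester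
Product: 9 (E)-3-(tert-butyldimethylsilyloxy)prop-1-enylboronic acid
Conditions: NaIO4 (3 equiv), NH4OAc (3 equiv), acetone/H2O, rt
Reagents that add atoms: water, O
Why: Periodate glycol cleavage of the pinacol unit pulls the ester hydrolysis to the free boronic acid under buffered, near-neutral conditions that should leave the silyl ether and the alkene geometry alone.

Step 6
Reactants: 9 (E)-3-(tert-butyldimethylsilyloxy)prop-1-enylboronic acid, 7 cis-1,2-dimethyl-1,2-dihydroacenaphthylene-1,2-diol
Product: 10 (E)-3-(tert-butyldimethylsilyloxy)prop-1-enylboronic acid mac ester (cyclic boronate of diol 7)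
Conditions: MgSO4, CH2Cl2, rt
Reagents that add atoms: none
Why: Dehydrative esterification of a boronic acid with a cis 1,2-diol, driven by the drying agent, gives the hindered five-membered boronate that step 7 needs.

Step 7
Reactants: 5 5-bromo-1,3-dimethoxy-2-(methoxymethoxy)benzene, 10 (E)-3-(tert-butyldimethylsilyloxy)prop-1-enylboronic acid mac ester, 3 2-[3-bromo-5-methoxy-4-(methoxymethoxy)phenyl]-1,3-dioxolane
Product: 13 mac ester of (1S,2R)-3-(tert-butyldimethylsilyloxy)-1-[3,5-dimethoxy-4-(methoxymethoxy)phenyl]-2-[5-(1,3-dioxolan-2-yl)-3-methoxy-2-(methoxymethoxy)phenyl]propylboronic acid, via syringyllithium 11 (not isolated), via lithium boron ate complex 12 (not isolated)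
Conditions: 5, t-BuLi (2 equiv), Et2O, −78 °C; 10 (1.05 equiv) in THF, −78 °C → rt; then 3, Pd(OAc)2 (3 mol %), (αS,α′S,Rp,Rp)-MandyPhos (3.6 mol %), KOTf (2 equiv), THF, 60 °C
Reagents that add atoms: none
Why: Bromine–lithium exchange gives 11, which adds to the boron of 10 to form the four-coordinate boronate 12; 3 adds oxidatively to zerovalent palladium bearing the bisphosphine, KOTf removes bromide, and the resulting cationic divalent arylpalladium binds the alkene of 12 and triggers 1,2-migration of the syringyl group from boron to the boron-bearing carbon anti to palladium, which bonds the neighbouring carbon before reductive elimination with retention joins that carbon to ring A. The closest known reaction type is the palladium-catalysed enantioselective conjunctive cross-coupling of β-substituted alkenyl boron ate complexes with aryl electrophiles, run with an organolithium-derived complex, an aryl bromide and a triflate salt as halide scavenger. No ring is closed; two carbon–carbon bonds and two stereocenters are formed. The configuration at the ring A carbon (later C3) is set by the ligand-controlled choice of alkene face for palladium, and the configuration at the boron-bearing carbon (later C2) follows from the anti-periplanar metallate shift on the E alkene, which gives the (1S,2R) isomer. The step needs the conjunctive path to beat direct transfer of the alkenyl group to palladium, which the hindered mac ester is there to suppress, and it needs reductive elimination to outrun β-hydride loss from the secondary alkylpalladium. Compound 11 is consumed by 10 before 3 is added, so it cannot exchange with the second bromide.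

Step 8
Reactants: 13 mac ester of the (1S,2R)-propylboronic acid
Product: 14 (1S,2R)-3-(tert-butyldimethylsilyloxy)-1-[3,5-dimethoxy-4-(methoxymethoxy)phenyl]-2-[5-(1,3-dioxolan-2-yl)-3-methoxy-2-(methoxymethoxy)phenyl]propan-1-ol
Conditions: 30% H2O2, 3 M aq. NaOH, THF, 0 °C → rt
Reagents that add atoms: hydrogen peroxide, OO
Why: Boron oxidation by hydroperoxide proceeds through a 1,2-shift of carbon from boron to oxygen with retention, so C1 stays S, and the acetals, the silyl ether and the masked aldehyde are stable to alkaline peroxide.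

Step 9
Reactants: 14 (1S,2R)-3-(tert-butyldimethylsilyloxy)-1-[3,5-dimethoxy-4-(methoxymethoxy)phenyl]-2-[5-(1,3-dioxolan-2-yl)-3-methoxy-2-(methoxymethoxy)phenyl]propan-1-ol
Product: 16 (2S,3R)-2-(4-hydroxy-3,5-dimethoxyphenyl)-3-(hydroxymethyl)-7-methoxy-2,3-dihydro-1-benzofuran-5-carbaldehyde, via deprotected open-chain diol 15 (not isolated)
Conditions: 3 M aq. HCl, THF, 45 °C, dilute
Reagents that add atoms: water, O
Why: Acid hydrolysis of both methoxymethyl ethers, the dioxolane and the silyl ether gives 15, whose para-hydroxybenzylic alcohol ionises (SN1, cation in resonance with a para-quinone methide) and is captured 5-exo by the ring A phenol; since this closure is reversible, the aryl group at C2 should settle trans to the C3 hydroxymethyl group, giving (2S) with net retention while C3 is untouched.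

Step 10
Reactants: 16 (2S,3R)-2-(4-hydroxy-3,5-dimethoxyphenyl)-3-(hydroxymethyl)-7-methoxy-2,3-dihydro-1-benzofuran-5-carbaldehyde
Product: 17 ethyl (2E)-3-[(2S,3R)-2-(4-hydroxy-3,5-dimethoxyphenyl)-3-(hydroxymethyl)-7-methoxy-2,3-dihydro-1-benzofuran-5-yl]prop-2-enoate
Conditions: Ph3P=CHCO2Et (2 equiv), toluene, 60 °C
Reagents that add atoms: ethyl (triphenylphosphoranylidene)acetate, CCOC(=O)C=P(c1ccccc1)(c1ccccc1)c1ccccc1
Why: Wittig olefination with a stabilised ylide is E-selective and tolerates the free phenol and primary alcohol, and the neutral conditions leave both stereocenters alone.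

Step 11
Reactants: 17 ethyl (2E)-3-[(2S,3R)-2-(4-hydroxy-3,5-dimethoxyphenyl)-3-(hydroxymethyl)-7-methoxy-2,3-dihydro-1-benzofuran-5-yl]prop-2-enoate
Product: 18 4-[(2S,3R)-3-(hydroxymethyl)-5-[(1E)-3-hydroxyprop-1-en-1-yl]-7-methoxy-2,3-dihydro-1-benzofuran-2-yl]-2,6-dimethoxyphenol (CNP0191372.1)
Conditions: i-Bu2AlH (6 equiv), THF/CH2Cl2, −78 → 0 °C; aq. potassium sodium tartrate
Reagents that add atoms: none
Why: 1,2-Reduction of the α,β-unsaturated ester by excess i-Bu2AlH at low temperature gives the allylic alcohol without touching the alkene, the first equivalents being consumed by the two hydroxyl groups.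

**Compound list**

1 | 5-bromovanillin (3-bromo-4-hydroxy-5-methoxybenzaldehyde) | COc1cc(C=O)cc(Br)c1O | starting material
2 | 2-bromo-4-(1,3-dioxolan-2-yl)-6-methoxyphenol | COc1cc(C2OCCO2)cc(Br)c1O | intermediate
3 | 2-[3-bromo-5-methoxy-4-(methoxymethoxy)phenyl]-1,3-dioxolane | COCOc1c(Br)cc(cc1OC)C1OCCO1 | intermediate
4 | 4-bromo-2,6-dimethoxyphenol | COc1cc(Br)cc(OC)c1O | starting material
5 | 5-bromo-1,3-dimethoxy-2-(methoxymethoxy)benzene | COCOc1c(OC)cc(Br)cc1OC | intermediate
6 | acenaphthoquinone (acenaphthylene-1,2-dione) | O=C1C(=O)c2cccc3cccc1c23 | starting material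
7 | cis-1,2-dimethyl-1,2-dihydroacenaphthylene-1,2-diol (mac diol) | C[C@@]1(O)c2cccc3cccc(c23)[C@]1(C)O | intermediate
8 | (E)-3-(tert-butyldimethylsilyloxy)prop-1-enylboronic acid pinacol ester | CC(C)(C)[Si](C)(C)OC/C=C/B1OC(C)(C)C(C)(C)O1 | starting material
9 | (E)-3-(tert-butyldimethylsilyloxy)prop-1-enylboronic acid | CC(C)(C)[Si](C)(C)OC/C=C/B(O)O | intermediate
10 | (E)-3-(tert-butyldimethylsilyloxy)prop-1-enylboronic acid mac ester | C[C@]12OB(/C=C/CO[Si](C)(C)C(C)(C)C)O[C@@]1(C)c1cccc3cccc2c13 | intermediate
11 | [3,5-dimethoxy-4-(methoxymethoxy)phenyl]lithium | [Li]c1cc(OC)c(OCOC)c(OC)c1 | intermediate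
12 | lithium boron ate complex of 10 carrying the syringyl group on boron | [Li+].C[C@]12O[B-](/C=C/CO[Si](C)(C)C(C)(C)C)(c3cc(OC)c(OCOC)c(OC)c3)O[C@@]1(C)c1cccc3cccc2c13 | intermediate
13 | mac ester of (1S,2R)-3-(tert-butyldimethylsilyloxy)-1-[3,5-dimethoxy-4-(methoxymethoxy)phenyl]-2-[5-(1,3-dioxolan-2-yl)-3-methoxy-2-(methoxymethoxy)phenyl]propylboronic acid | COCOc1c(OC)cc(cc1OC)[C@@H](B2O[C@]3(C)c4cccc5cccc(c45)[C@]3(C)O2)[C@@H](CO[Si](C)(C)C(C)(C)C)c1cc(cc(OC)c1OCOC)C1OCCO1 | intermediate
14 | (1S,2R)-3-(tert-butyldimethylsilyloxy)-1-[3,5-dimethoxy-4-(methoxymethoxy)phenyl]-2-[5-(1,3-dioxolan-2-yl)-3-methoxy-2-(methoxymethoxy)phenyl]propan-1-ol | COCOc1c(OC)cc(cc1OC)[C@@H](O)[C@@H](CO[Si](C)(C)C(C)(C)C)c1cc(cc(OC)c1OCOC)C1OCCO1 | intermediate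
15 | (1S,2R)-2-(5-formyl-2-hydroxy-3-methoxyphenyl)-1-(4-hydroxy-3,5-dimethoxyphenyl)propane-1,3-diol | COc1cc(cc(OC)c1O)[C@@H](O)[C@@H](CO)c1cc(C=O)cc(OC)c1O | intermediate
16 | (2S,3R)-2-(4-hydroxy-3,5-dimethoxyphenyl)-3-(hydroxymethyl)-7-methoxy-2,3-dihydro-1-benzofuran-5-carbaldehyde | COc1cc([C@H]2Oc3c(OC)cc(C=O)cc3[C@@H]2CO)cc(OC)c1O | intermediate
17 | ethyl (2E)-3-[(2S,3R)-2-(4-hydroxy-3,5-dimethoxyphenyl)-3-(hydroxymethyl)-7-methoxy-2,3-dihydro-1-benzofuran-5-yl]prop-2-enoate | COc1cc([C@H]2Oc3c(OC)cc(/C=C/C(=O)OCC)cc3[C@@H]2CO)cc(OC)c1O | intermediate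
18 | 4-[(2S,3R)-3-(hydroxymethyl)-5-[(1E)-3-hydroxyprop-1-en-1-yl]-7-methoxy-2,3-dihydro-1-benzofuran-2-yl]-2,6-dimethoxyphenol | COc1cc([C@H]2Oc3c(OC)cc(/C=C/CO)cc3[C@@H]2CO)cc(OC)c1O | target

**Step count**

Total steps: 11. Longest linear sequence: 7 steps (for example 8 → 9 → 10 → 13 → 14 → 16 → 17 → 18).

**Steps most likely to fail**

Step 7. The arylpalladium from 3 carries an ortho methoxymethoxy group and must bind a hindered, β-substituted alkene. If this is slow, direct transfer of the alkenyl group, β-hydride or β-siloxy elimination from the secondary alkylpalladium, or poor facial selectivity could take over. The fallback is an auxiliary-controlled aldol route that sets out from 3 and 5 and comes back at 16. Bromide 3 is coupled with the Reformatsky reagent BrZnCH2CO2Et under Pd2(dba)3 and XPhos in THF to give ethyl 2-[5-(1,3-dioxolan-2-yl)-3-methoxy-2-(methoxymethoxy)phenyl]acetate F1. This is saponified with LiOH to 2-[5-(1,3-dioxolan-2-yl)-3-methoxy-2-(methoxymethoxy)phenyl]acetic acid F2, which is joined through its pivaloyl mixed anhydride to lithiated (S)-4-benzyl-1,3-oxazolidin-2-one to give the N-arylacetyl oxazolidinone F3. Bromide 5 is lithiated as in step 7 and 11 is quenched with DMF to give 3,5-dimethoxy-4-(methoxymethoxy)benzaldehyde F4. The dibutylboron Z-enolate of F3 (Bu2BOTf, i-Pr2NEt, CH2Cl2, −78 °C) adds to F4 in an Evans syn aldol reaction to give the (2S,3S) aldol adduct F5. Reductive removal of the auxiliary with LiBH4 gives (1S,2R)-1-[3,5-dimethoxy-4-(methoxymethoxy)phenyl]-2-[5-(1,3-dioxolan-2-yl)-3-methoxy-2-(methoxymethoxy)phenyl]propane-1,3-diol F6, the desilyl analogue of 14 with the same configuration. F6 under the acid conditions of step 9 gives 16.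

Step 9. After ionisation at C2 the cation may lose the C3 proton (erasing the C3 stereocenter), lose the hydroxymethyl carbon as formaldehyde, or react between molecules before the phenol, deactivated by the para formyl group, captures it. The fallback closes the ring before unmasking; it sets out from 14 and comes back at 16. Compound 14 is treated with BF3·OEt2 in CH2Cl2 at −78 °C, so that the benzylic cation is captured by the oxygen of the neighbouring aryl methoxymethyl ether and the oxonium ion sheds the methoxymethyl cation. This should give the still protected trans ring compound (2S,3R)-3-[(tert-butyldimethylsilyloxy)methyl]-2-[3,5-dimethoxy-4-(methoxymethoxy)phenyl]-5-(1,3-dioxolan-2-yl)-7-methoxy-2,3-dihydro-1-benzofuran F7. The remaining acetal and silyl groups of F7 are then removed with aqueous HCl in THF at room temperature, where the closed aryl ether should not reopen, to give 16.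

Step 5. The periodate cleavage may stall, the free alkenylboronic acid may dehydrate to boroxine mixtures or protodeboronate on handling, and the allylic silyl ether may be lost. The fallback avoids the free boronic acid; it sets out from 8 and comes back at 10. Ester 8 is treated with KHF2 in aqueous methanol to give potassium (E)-[3-(tert-butyldimethylsilyloxy)prop-1-enyl]trifluoroborate F8. F8, diol 7 and Me3SiCl in MeCN then give 10, fluoride being abstracted by silicon and the transient difluoroborane being esterified by the diol.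

Further compounds
F1 | step 7 | ethyl 2-[5-(1,3-dioxolan-2-yl)-3-methoxy-2-(methoxymethoxy)phenyl]acetate | CCOC(=O)Cc1cc(cc(OC)c1OCOC)C1OCCO1
F2 | step 7 | 2-[5-(1,3-dioxolan-2-yl)-3-methoxy-2-(methoxymethoxy)phenyl]acetic acid | OC(=O)Cc1cc(cc(OC)c1OCOC)C1OCCO1
F3 | step 7 | (4S)-4-benzyl-3-{2-[5-(1,3-dioxolan-2-yl)-3-methoxy-2-(methoxymethoxy)phenyl]acetyl}-1,3-oxazolidin-2-one | O=C1OC[C@H](Cc2ccccc2)N1C(=O)Cc1cc(cc(OC)c1OCOC)C1OCCO1
F4 | step 7 | 3,5-dimethoxy-4-(methoxymethoxy)benzaldehyde | COCOc1c(OC)cc(C=O)cc1OC
F5 | step 7 | (4S)-4-benzyl-3-{(2S,3S)-3-[3,5-dimethoxy-4-(methoxymethoxy)phenyl]-2-[5-(1,3-dioxolan-2-yl)-3-methoxy-2-(methoxymethoxy)phenyl]-3-hydroxypropanoyl}-1,3-oxazolidin-2-one | O=C1OC[C@H](Cc2ccccc2)N1C(=O)[C@@H](c1cc(cc(OC)c1OCOC)C1OCCO1)[C@H](O)c1cc(OC)c(OCOC)c(OC)c1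
F6 | step 7 | (1S,2R)-1-[3,5-dimethoxy-4-(methoxymethoxy)phenyl]-2-[5-(1,3-dioxolan-2-yl)-3-methoxy-2-(methoxymethoxy)phenyl]propane-1,3-diol | OC[C@@H](c1cc(cc(OC)c1OCOC)C1OCCO1)[C@H](O)c1cc(OC)c(OCOC)c(OC)c1
F7 | step 9 | (2S,3R)-3-[(tert-butyldimethylsilyloxy)methyl]-2-[3,5-dimethoxy-4-(methoxymethoxy)phenyl]-5-(1,3-dioxolan-2-yl)-7-methoxy-2,3-dihydro-1-benzofuran | COc1cc([C@H]2Oc3c(OC)cc(C4OCCO4)cc3[C@@H]2CO[Si](C)(C)C(C)(C)C)cc(OC)c1OCOC
F8 | step 5 | potassium (E)-[3-(tert-butyldimethylsilyloxy)prop-1-enyl]trifluoroborate | [K+].F[B-](F)(F)/C=C/CO[Si](C)(C)C(C)(C)C
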